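## Retrosynthetic overview

1. Target 20 ← diol 19 (MnO2) ← seco-aldehyde 16 (desulfonylation/reduction, desilylation); the enal carbon is carried from the start as a silyloxymethyl group on the epoxide.
2. Key disconnection: the cyclohexane ring of 16 ← acyclic epoxy-tetraene sulfone 13 in one cationic cascade patterned on the oxidosqualene → marneral (iridal) pathway.
3. Ring order: ring A closes first (C4–C5), ring B second (C9–C10). After three 1,2-shifts, ring A is opened again by Grob fragmentation (C3–C4), so ring B is the only ring left.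
4. 13 ← farnesyl sulfone 11 + allylic chloride 9 (C11–C12 bond); 9 ← (2Z,6E)-farnesol 4 (terminal oxidation, Sharpless epoxidation); 4 ← prenol 1 + geranyl bromide 2.

Assumption: the target is taken exactly as the SMILES reads, that is (2S,3R,4R) in cyclohexylidene numbering, a (2Z)-enal and an all-E side chain.

Numbering in the text: the polyene and the transient decalin are labelled as in triterpenes. C3 is the epoxide CH, C4 the epoxide quaternary carbon, C5/C10 the first olefin, C8/C9 the second (Z) olefin, C11 the CH2 next to C9, and C12 the sulfonyl carbon. β is the face that carries the C10 methyl group after ring closure.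

## Route

Step 1
Reactants: 1 prenol (3-methylbut-2-en-1-ol); 2 geranyl bromide ((2E)-1-bromo-3,7-dimethylocta-2,6-diene)
Product: 4 (2Z,6E)-farnesol, via dilithio prenol dianion 3 (not isolated)
Conditions: n-BuLi (2.1 equiv), TMEDA, Et2O/hexane, 0 °C → rt; then 2, −78 → 0 °C
Reagents that add atoms: none
Why: Alkoxide-directed allylic lithiation removes a proton from the methyl group cis to CH2OLi, and the allyl dianion is alkylated at its CH2 terminus by the allylic bromide (SN2), so the new chain sits cis to CH2OH (2Z) while the 6E olefin comes unchanged from 2; no stereocentre is formed.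

Step 2
Reactants: 4 (2Z,6E)-farnesol
Product: 6 (2Z,6E)-farnesyl chloride, via allylic mesylate 5 (not isolated)
Conditions: MsCl, s-collidine, LiCl, DMF, 0 °C
Reagents that add atoms: lithium chloride, [Li+].[Cl-] (methanesulfonyl chloride, CS(=O)(=O)Cl, only builds the leaving group of 5)
Why: Mesylation followed by SN2 displacement with chloride at the primary allylic carbon under buffered conditions gives allylic chlorides without allylic transposition or Z/E leakage.

Step 3
Reactants: 6 (2Z,6E)-farnesyl chloride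
Product: 7 (2E,6E,10Z)-12-chloro-2,6,10-trimethyldodeca-2,6,10-trien-1-ol
Conditions: SeO2 (0.1 equiv), t-BuOOH (3 equiv), salicylic acid (0.1 equiv), CH2Cl2, rt
Reagents that add atoms: tert-butyl hydroperoxide, CC(C)(C)OO (oxygen relayed through SeO2, O=[Se]=O)
Why: Riley-type allylic oxidation in its catalytic form (ene reaction, then [2,3]-sigmatropic shift) functionalises the (E)-methyl group of the terminal isopropylidene unit, the most electron-rich and least hindered olefin (the olefin next to CH2Cl is switched off inductively); the cyclic transition state fixes the E geometry and no stereocentre is formed.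

Step 4
Reactants: 7 (2E,6E,10Z)-12-chloro-2,6,10-trimethyldodeca-2,6,10-trien-1-ol
Product: 8 [(2S,3S)-3-[(3E,7Z)-9-chloro-3,7-dimethylnona-3,7-dien-1-yl]-2-methyloxiran-2-yl]methanol
Conditions: Ti(OiPr)4 (10 mol %), L-(+)-diethyl tartrate (12 mol %), t-BuOOH, 4 Å sieves, CH2Cl2, −20 °C
Reagents that add atoms: tert-butyl hydroperoxide, CC(C)(C)OO
Why: Sharpless asymmetric epoxidation touches only the olefin of the allylic alcohol, and with L-(+)-tartrate an (E)-2-methylalk-2-en-1-ol gives the (2S,3S)-epoxide; this sets both epoxide stereocentres (the CH carbon is S, as in (3S)-oxidosqualene), from which all ring stereocentres are later derived.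

Step 5
Reactants: 8 [(2S,3S)-3-[(3E,7Z)-9-chloro-3,7-dimethylnona-3,7-dien-1-yl]-2-methyloxiran-2-yl]methanol
Product: 9 tert-butyl{[(2S,3S)-3-[(3E,7Z)-9-chloro-3,7-dimethylnona-3,7-dien-1-yl]-2-methyloxiran-2-yl]methoxy}diphenylsilane
Conditions: TBDPSCl, imidazole, CH2Cl2, 0 °C
Reagents that add atoms: tert-butyl(chloro)diphenylsilane, CC(C)(C)[Si](Cl)(c1ccccc1)c1ccccc1
Why: Silylation of the primary alcohol gives a bulky, non-chelating and non-participating ether, so that the epoxide later opens at its tertiary carbon and the group survives BF3; the stereocentres are untouched.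

Step 6
Reactants: 10 (2E,6E)-farnesyl bromide
Product: 11 (2E,6E)-farnesyl phenyl sulfone
Conditions: PhSO2Na, DMF, rt
Reagents that add atoms: sodium benzenesulfinate, [Na+].[O-]S(=O)c1ccccc1
Why: SN2 S-alkylation of the sulfinate by the primary allylic bromide in a dipolar aprotic solvent leaves the E,E geometry untouched.

Step 7
Reactants: 11 (2E,6E)-farnesyl phenyl sulfone; 9 silyl ether chloride
Product: 13 tert-butyl({(2S,3S)-2-methyl-3-[(3E,7Z,11E,15E)-3,7,12,16,20-pentamethyl-10-(phenylsulfonyl)henicosa-3,7,11,15,19-pentaen-1-yl]oxiran-2-yl}methoxy)diphenylsilane, via lithiated sulfone 12 (not isolated)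
Conditions: n-BuLi, THF, −78 °C; then 9, DMPU, −78 → 0 °C
Reagents that add atoms: none
Why: Alkylation of the sulfone-stabilised allyl anion at its α-carbon by the primary allylic chloride (SN2, Biellmann-type tail-to-tail prenyl coupling) leaves the Z olefin, epoxide and silyl ether intact at low temperature; the new sulfonyl-bearing stereocentre forms without control (about 1:1) and is erased in step 9.

Step 8
Reactants: 13 epoxy-tetraene sulfone
Product: 16 3-[(1S,2R,3R,6Z)-6-[1-(tert-butyldiphenylsilyloxy)propan-2-ylidene]-2,3-dimethyl-2-[(3E,7E)-4,8,12-trimethyl-2-(phenylsulfonyl)trideca-3,7,11-trien-1-yl]cyclohexyl]propanal, via C8 cation zwitterion 14 (not isolated), via C5 cation zwitterion 15 (not isolated)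
Conditions: BF3·OEt2 (3 equiv), CH2Cl2 (0.005 M), −78 → −30 °C; then Et3N
Reagents that add atoms: none
Why: Proposed new method: BF3 opens the epoxide at its tertiary carbon with anti attack by the E olefin and then by the Z olefin through an all-chair fold (Stork–Eschenmoser stereospecificity), and the Z geometry puts H9 on the β face, which is what the ring B boat does in the enzyme; in the resulting zwitterion 14 the C8 cation cannot close a third ring because the neighbouring chain olefin is deactivated by the allylic sulfonyl group, so suprafacial 1,2-shifts (H9β to C8, 10β-methyl to C9, H5α to C10) carry the charge toward the alkoxytrifluoroborate and fix C8, C9 and C10 from the single epoxide configuration; cation 15 then collapses by Grob (retro-Prins) cleavage of C3–C4 through the ring A chair in which the 4α-CH2OSi group is axial, which gives the aldehyde and the tetrasubstituted olefin with CH2OSi cis to C10; the closest known reaction types are Lewis acid epoxy-polyene cyclisation, BF3-induced hydride/methyl backbone rearrangement of 8-drimanyl cations, and acid-induced retro-Prins fragmentation of 1,3-hydroxy carbocations.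

Step 9
Reactants: 16 seco-aldehyde sulfone
Product: 18 3-[(1S,2R,3R,6Z)-6-[1-(tert-butyldiphenylsilyloxy)propan-2-ylidene]-2,3-dimethyl-2-[(3E,7E)-4,8,12-trimethyltrideca-3,7,11-trien-1-yl]cyclohexyl]propan-1-ol, via hydroxy sulfone 17 (not isolated)
Conditions: LiBHEt3 (4 equiv), PdCl2(dppp) (5 mol %; dppp = 1,3-bis(diphenylphosphino)propane), THF, 0 °C
Reagents that add atoms: none
Why: LiBHEt3 reduces the aldehyde at once, and zerovalent palladium formed in situ ionises the allylic sulfone to a π-allyl complex that takes hydride at its less substituted terminus, so the E trisubstituted olefin stays in place (palladium-catalysed reductive desulfonylation); the allylic silyl ether is not ionised and the uncontrolled stereocentre disappears.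

Step 10
Reactants: 18 silyl ether alcohol
Product: 19 (2Z)-2-[(2S,3R,4R)-2-(3-hydroxypropyl)-3,4-dimethyl-3-[(3E,7E)-4,8,12-trimethyltrideca-3,7,11-trien-1-yl]cyclohexylidene]propan-1-ol
Conditions: Bu4NF, THF, 0 °C → rt
Reagents that add atoms: none
Why: Fluoride-induced cleavage of the Si–O bond (desilylation); nothing else in 18 reacts and no stereocentre is touched.

Step 11
Reactants: 19 diol
Product: 20 (2Z)-2-[(2S,3R,4R)-2-(3-hydroxypropyl)-3,4-dimethyl-3-[(3E,7E)-4,8,12-trimethyltrideca-3,7,11-trien-1-yl]cyclohexylidene]propanal (target)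
Conditions: MnO2 (20 equiv), CH2Cl2, rt
Reagents that add atoms: none
Why: MnO2 oxidises allylic alcohols chemoselectively, so the saturated primary alcohol is untouched, and the neutral heterogeneous conditions keep the Z geometry and the stereocentre next to the enal intact.

## Compound list

1 | prenol (3-methylbut-2-en-1-ol) | CC(C)=CCO | starting material
2 | geranyl bromide | CC(C)=CCC/C(C)=C/CBr | starting material
3 | lithium (2Z)-4-lithio-3-methylbut-2-en-1-olate (formed in the flask) | [Li]C/C(C)=C\CO[Li] | intermediate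
4 | (2Z,6E)-farnesol | CC(C)=CCC/C(C)=C/CC/C(C)=C\CO | intermediate
5 | (2Z,6E)-farnesyl methanesulfonate (formed in the flask) | CC(C)=CCC/C(C)=C/CC/C(C)=C\COS(C)(=O)=O | intermediate
6 | (2Z,6E)-farnesyl chloride | CC(C)=CCC/C(C)=C/CC/C(C)=C\CCl | intermediate
7 | (2E,6E,10Z)-12-chloro-2,6,10-trimethyldodeca-2,6,10-trien-1-ol | OC/C(C)=C/CC/C(C)=C/CC/C(C)=C\CCl | intermediate
8 | [(2S,3S)-3-[(3E,7Z)-9-chloro-3,7-dimethylnona-3,7-dien-1-yl]-2-methyloxiran-2-yl]methanol | OC[C@]1(C)O[C@H]1CC/C(C)=C/CC/C(C)=C\CCl | intermediate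
9 | tert-butyldiphenylsilyl ether of 8 | CC(C)(C)[Si](OC[C@]1(C)O[C@H]1CC/C(C)=C/CC/C(C)=C\CCl)(c2ccccc2)c3ccccc3 | intermediate
10 | (2E,6E)-farnesyl bromide | CC(C)=CCC/C(C)=C/CC/C(C)=C/CBr | starting material
11 | (2E,6E)-farnesyl phenyl sulfone | CC(C)=CCC/C(C)=C/CC/C(C)=C/CS(=O)(=O)c1ccccc1 | intermediate
12 | α-lithio derivative of 11 (formed in the flask) | CC(C)=CCC/C(C)=C/CC/C(C)=C/C([Li])S(=O)(=O)c1ccccc1 | intermediate
13 | epoxy-tetraene sulfone: (2S,3S)-epoxide with E-CH2OTBDPS, 3E,7Z,11E,15E chain, PhSO2 on C12 (both epimers at that carbon) | CC(C)(C)[Si](OC[C@]1(C)O[C@H]1CC/C(C)=C/CC/C(C)=C\CC(/C=C(\C)CC/C=C(\C)CCC=C(C)C)S(=O)(=O)c2ccccc2)(c3ccccc3)c4ccccc4 | intermediate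
14 | bicyclic C8 carbocation, zwitterion with the C3 alkoxytrifluoroborate (3β-O, 4α-CH2OTBDPS, 5α-H, 10β-CH3, 9β-H; formed in the flask) | F[B-](F)(F)O[C@H]1CC[C@@]2(C)[C@@H](CC[C+](C)[C@H]2CC(S(=O)(=O)c3ccccc3)/C=C(\C)CC/C=C(\C)CCC=C(C)C)[C@]1(C)CO[Si](C(C)(C)C)(c4ccccc4)c5ccccc5 | intermediate
15 | rearranged C5 carbocation, same zwitterion type (8α-CH3, 8β-H, 9β-CH3, 10α-H; formed in the flask) | F[B-](F)(F)O[C@H]1CC[C@@H]2[C+](CC[C@@H](C)[C@@]2(C)CC(S(=O)(=O)c3ccccc3)/C=C(\C)CC/C=C(\C)CCC=C(C)C)[C@]1(C)CO[Si](C(C)(C)C)(c4ccccc4)c5ccccc5 | intermediate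
16 | seco-aldehyde sulfone (ring configured as in 20; CH2OTBDPS cis to the ring CH; both epimers at the sulfonyl carbon) | CC(C)=CCC/C(C)=C/CC/C(C)=C/C(C[C@]1(C)[C@H](C)CC/C(=C(\C)CO[Si](C(C)(C)C)(c2ccccc2)c3ccccc3)[C@H]1CCC=O)S(=O)(=O)c4ccccc4 | intermediate
17 | hydroxy sulfone, the primary alcohol of 16 (formed in the flask) | CC(C)=CCC/C(C)=C/CC/C(C)=C/C(C[C@]1(C)[C@H](C)CC/C(=C(\C)CO[Si](C(C)(C)C)(c2ccccc2)c3ccccc3)[C@H]1CCCO)S(=O)(=O)c4ccccc4 | intermediate
18 | allylic tert-butyldiphenylsilyl ether of diol 19 | CC(C)=CCC/C(C)=C/CC/C(C)=C/CC[C@]1(C)[C@H](C)CC/C(=C(\C)CO[Si](C(C)(C)C)(c2ccccc2)c3ccccc3)[C@H]1CCCO | intermediate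
19 | (2Z)-2-[(2S,3R,4R)-2-(3-hydroxypropyl)-3,4-dimethyl-3-[(3E,7E)-4,8,12-trimethyltrideca-3,7,11-trien-1-yl]cyclohexylidene]propan-1-ol | CC(C)=CCC/C(C)=C/CC/C(C)=C/CC[C@]1(C)[C@H](C)CC/C(=C(\C)CO)[C@H]1CCCO | intermediate
20 | (2Z)-2-[(2S,3R,4R)-2-(3-hydroxypropyl)-3,4-dimethyl-3-[(3E,7E)-4,8,12-trimethyltrideca-3,7,11-trien-1-yl]cyclohexylidene]propanal | CC(C)=CCC/C(C)=C/CC/C(C)=C/CC[C@]1(C)[C@H](C)CC/C(=C(\C)C=O)[C@H]1CCCO | target

## Step count and weak points

Total: 11 steps. Longest linear sequence: 10 steps (steps 1–5 and 7–11); step 6 is a one-step side branch.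

Most likely to fail, first: step 8. The cascade can leak at each cation: proton loss before the shifts, methyl migration to C5 instead of C3–C4 cleavage, fragmentation from a twist conformer (which would give the E allyl ether), or re-addition of the BF3-bound aldehyde to an olefin. The fallback sets out from 13 and comes back at 16 in two separate operations. 13 is cyclised with MeAlCl2 (CH2Cl2, −78 °C), whose methyl–aluminium bond destroys the proton released after ring B closure, so the sequence stops on purpose at bicyclic 9β-H drim-7-ene alcohol F1, which is isolated. F1 is then re-ionised at C8 by protonation of its ring olefin with TfOH (0.2 equiv) in CH2Cl2/(CF3)2CHOH at −40 °C, where the free C3 hydroxyl drives the shifts and the Grob opening to 16.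

Second: step 3. The SeO2 oxidation of a triene that carries an allylic chloride may give mixtures (attack at the central olefin, loss of chloride). The fallback sets out from 4 and comes back at 9 and carries the chain end as an ester instead. Ac2O/pyridine gives (2Z,6E)-farnesyl acetate F2; SeO2/t-BuOOH gives 12-hydroxy acetate F3; Sharpless epoxidation as in step 4 gives epoxy alcohol acetate F4; TBDPSCl/imidazole gives silyl ether acetate F5; K2CO3/MeOH frees allylic alcohol F6; MsCl/s-collidine/LiCl as in step 2 gives 9.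

Third: step 1. The dianion alkylation may give low conversion or attack through the internal allyl position. The fallback sets out from 2 and comes back at 4 and builds the Z olefin by carbocupration instead. Lithiated 1-(trimethylsilyl)propyne (n-BuLi, THF, −78 °C) is alkylated by 2 at its propargylic carbon to give silyl enyne F7. MeLi·LiBr followed by ClCO2Me gives ynoate F8. Me2CuLi (THF, −78 °C, protic quench) adds methyl and hydrogen syn to give methyl (2Z,6E)-farnesoate F9, and i-Bu2AlH (CH2Cl2, −78 °C) reduces it to 4.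

## Further compounds

F1 | step 8 | bicyclic olefin alcohol: decalin with 3β-OH, 4α-CH2OTBDPS, 4β-CH3, 5α-H, 10β-CH3, 9β-H, C7=C8 olefin with C8 methyl, and the (3E,7E)-4,8,12-trimethyl-2-(phenylsulfonyl)trideca-3,7,11-trien-1-yl chain on C9α | O[C@H]1CC[C@@]2(C)[C@@H](CC=C(C)[C@H]2CC(S(=O)(=O)c3ccccc3)/C=C(\C)CC/C=C(\C)CCC=C(C)C)[C@]1(C)CO[Si](C(C)(C)C)(c4ccccc4)c5ccccc5
F2 | step 3 | (2Z,6E)-farnesyl acetate | CC(C)=CCC/C(C)=C/CC/C(C)=C\COC(C)=O
F3 | step 3 | (2Z,6E,10E)-12-hydroxy-3,7,11-trimethyldodeca-2,6,10-trien-1-yl acetate | OC/C(C)=C/CC/C(C)=C/CC/C(C)=C\COC(C)=O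
F4 | step 3 | (2Z,6E)-9-[(2S,3S)-3-(hydroxymethyl)-3-methyloxiran-2-yl]-3,7-dimethylnona-2,6-dien-1-yl acetate | OC[C@]1(C)O[C@H]1CC/C(C)=C/CC/C(C)=C\COC(C)=O
F5 | step 3 | tert-butyldiphenylsilyl ether of F4 | CC(C)(C)[Si](OC[C@]1(C)O[C@H]1CC/C(C)=C/CC/C(C)=C\COC(C)=O)(c2ccccc2)c3ccccc3
F6 | step 3 | (2Z,6E)-9-[(2S,3S)-3-[(tert-butyldiphenylsilyloxy)methyl]-3-methyloxiran-2-yl]-3,7-dimethylnona-2,6-dien-1-ol | CC(C)(C)[Si](OC[C@]1(C)O[C@H]1CC/C(C)=C/CC/C(C)=C\CO)(c2ccccc2)c3ccccc3
F7 | step 1 | trimethyl[(5E)-6,10-dimethylundeca-5,9-dien-1-yn-1-yl]silane | C[Si](C)(C)C#CCC/C=C(\C)CCC=C(C)C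
F8 | step 1 | methyl (6E)-7,11-dimethyldodeca-6,10-dien-2-ynoate | COC(=O)C#CCC/C=C(\C)CCC=C(C)C
F9 | step 1 | methyl (2Z,6E)-farnesoate | COC(=O)/C=C(C)\CC/C=C(\C)CCC=C(C)C
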